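**Retrosynthetic overview**
1. Target ⇒ central ArCH2–C(ring) bond: photochemical o-quinone-methide coupling of the aromatic Mannich base 14 with the chiral acylfilicinic acid 11.
2. 11 ⇒ Claisen (Dieckmann) ring closure of the 2,2-disubstituted 3,5,7-triketo ester 10, made from quaternary β-keto ester 7 and diketene.
3. 7 ⇒ (S)-ethyl 3-hydroxybutanoate by two chelate-controlled Fráter–Seebach alkylations (geranyl bromide, then MeI), then oxidation that erases the controlling carbinol.
4. 14 ⇒ 2,4,6-trihydroxybutyrophenone by C-geranylation and Mannich aminomethylation.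
5. Ring order: the dienone ring is the only ring built (step 4); the aromatic ring is bought.

Assumption: the target is taken in the drawn tautomer, where its one stereocentre (C-4 of the dienone ring) is R; compounds 1 (≥98% ee), 2, 8 and 12 are bought.
Abbreviation: geranyl = (2E)-3,7-dimethylocta-2,6-dien-1-yl.

**Step 1**
Reactants: 1 ethyl (S)-3-hydroxybutanoate; 2 geranyl bromide
Product: 4 ethyl (2S,3S)-2-geranyl-3-hydroxybutanoate, via chelated dilithium dianion 3 (not isolated)
Conditions: LDA (2.2 equiv), THF, −78 → −20 °C; 2 (1.1 equiv), DMPU, −78 → 0 °C; H2O quench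
Reagents that add atoms: none
Why: Fráter–Seebach alkylation, in which the Li-chelated enolate/alkoxide dianion is C-alkylated by the allylic bromide (SN2, E-alkene untouched) anti to the C3 methyl; the new C2 configuration is only transient because C2 is re-enolised in step 2.

**Step 2**
Reactants: 4 ethyl (2S,3S)-2-geranyl-3-hydroxybutanoate
Product: 6 ethyl (2R,3S)-2-geranyl-3-hydroxy-2-methylbutanoate, via chelated dilithium dianion 5 (not isolated)
Conditions: LDA (2.3 equiv), THF, −78 → −10 °C; MeI (1.5 equiv), DMPU, −78 → 0 °C; H2O quench
Reagents that add atoms: iodomethane, CI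
Why: Second Fráter–Seebach alkylation, in which MeI again enters anti to the C3 methyl (the face geranyl took in step 1), so the purchased C3 stereocentre sets the quaternary centre as 2R; the minor C2 epimer is removed by chromatography here, because after step 3 it would be the enantiomer.

**Step 3**
Reactants: 6 ethyl (2R,3S)-2-geranyl-3-hydroxy-2-methylbutanoate
Product: 7 ethyl (2R)-2-geranyl-2-methyl-3-oxobutanoate
Conditions: Dess–Martin periodinane (1.3 equiv), CH2Cl2, 0 °C → rt
Reagents that add atoms: none
Why: Dess–Martin oxidation of the hindered secondary alcohol under neutral conditions (no retro-aldol, alkenes inert) erases the controlling carbinol and leaves a non-enolisable quaternary centre with distinct ester and ketone arms.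

**Step 4**
Reactants: 7 ethyl (2R)-2-geranyl-2-methyl-3-oxobutanoate; 8 diketene
Product: 11 (4R)-2-acetyl-4-geranyl-3,5-dihydroxy-4-methylcyclohexa-2,5-dien-1-one, via lithium enolate 9 (not isolated), via triketo ester 10 (not isolated)
Conditions: LDA (1.05 equiv), THF, −78 °C; cannulate into 8 (1.1 equiv), THF, −78 → −40 °C; LiHMDS (2.5 equiv), −40 °C → rt; 1 M HCl
Reagents that add atoms: none
Why: Only the acetyl CH3 of 7 can be deprotonated, diketene C-acetoacetylates enolate 9 to the 3,5,7-triketo ester 10, and its C6 carbanion closes the ring on the ester (biomimetic polyketide Claisen/Dieckmann cyclisation; the aldol mode is blocked by the quaternary C2), so the ester carbon ends up next to the acetyl-bearing carbon and the R centre is carried over with no bond to it broken.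

**Step 5**
Reactants: 12 1-(2,4,6-trihydroxyphenyl)butan-1-one; 2 geranyl bromide
Product: 13 1-(3-geranyl-2,4,6-trihydroxyphenyl)butan-1-one
Conditions: NaOMe (1.0 equiv), MeOH, 0 °C → rt; 2 (0.9 equiv) added slowly
Reagents that add atoms: none
Why: C-alkylation of the phloroglucinol monoanion by the allylic bromide in protic medium at one of the two equivalent free ring carbons, with the E geometry of the bromide retained.

**Step 6**
Reactants: 13 1-(3-geranyl-2,4,6-trihydroxyphenyl)butan-1-one
Product: 14 1-[3-(dimethylaminomethyl)-5-geranyl-2,4,6-trihydroxyphenyl]butan-1-one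
Conditions: CH2(NMe2)2 (1.2 equiv), THF, 0 °C → rt; evaporate, use without chromatography
Reagents that add atoms: bis(dimethylamino)methane, CN(C)CN(C)C
Why: Mannich aminomethylation, in which the acidic phenol opens the aminal to the iminium ion that attacks the only remaining ring CH.

**Step 7**
Reactants: 14 1-[3-(dimethylaminomethyl)-5-geranyl-2,4,6-trihydroxyphenyl]butan-1-one; 11 (4R)-2-acetyl-4-geranyl-3,5-dihydroxy-4-methylcyclohexa-2,5-dien-1-one
Product: 16 (4R)-2-acetyl-6-[(3-butanoyl-5-geranyl-2,4,6-trihydroxyphenyl)methyl]-4-geranyl-3,5-dihydroxy-4-methylcyclohexa-2,5-dien-1-one (CNP0209203.1), via o-quinone methide 15 (not isolated)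
Conditions: 14 (1.2 equiv), 11 (1.0 equiv), hν (365 nm LED), MeCN–H2O 9:1, N2, 15 °C
Reagents that add atoms: none
Why: Proposed new method: photo-deaminative methylene coupling, in which the vinylogous acid 11 protonates 14 to a tight ammonium/filicinate ion pair, 365 nm excitation of the aminomethyl-phenol triggers excited-state proton transfer and C–N heterolysis to o-quinone methide 15 (releasing HNMe2), and 15 is captured at once by C-6 of its own counter-anion in a 1,4-addition driven by rearomatisation, at neutral pH and 15 °C where thermal methylene scrambling to homodimers and chroman formation from the geranyl phenol are slow; the closest known reaction type is the photochemical generation of o-quinone methides from phenolic Mannich bases or o-hydroxybenzyl alcohols with capture by N, S or O nucleophiles and enol ethers, together with the thermal Mannich-base route to methylene-bis-phloroglucinols, and it has not been shown for an acylphloroglucinol Mannich base or for C–C capture by a cyclic β-triketone; the stereocentre is not touched.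

**Compound list**
1 | ethyl (S)-3-hydroxybutanoate | CCOC(=O)C[C@H](C)O | starting material
2 | geranyl bromide | BrC/C=C(\C)CCC=C(C)C | starting material
3 | chelated dilithium dianion of 1 | [Li+].[Li+].CCO/C([O-])=C/[C@H](C)[O-] | intermediate
4 | ethyl (2S,3S)-2-geranyl-3-hydroxybutanoate | CCOC(=O)[C@@H](C/C=C(\C)CCC=C(C)C)[C@H](C)O | intermediate
5 | chelated dilithium dianion of 4 | [Li+].[Li+].CCO/C([O-])=C(\C/C=C(\C)CCC=C(C)C)[C@H](C)[O-] | intermediate
6 | ethyl (2R,3S)-2-geranyl-3-hydroxy-2-methylbutanoate | CCOC(=O)[C@](C)(C/C=C(\C)CCC=C(C)C)[C@H](C)O | intermediate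
7 | ethyl (2R)-2-geranyl-2-methyl-3-oxobutanoate | CCOC(=O)[C@](C)(C/C=C(\C)CCC=C(C)C)C(C)=O | intermediate
8 | diketene (4-methylideneoxetan-2-one) | C=C1CC(=O)O1 | starting material
9 | lithium enolate of 7 (at the acetyl CH3) | [Li+].CCOC(=O)[C@](C)(C/C=C(\C)CCC=C(C)C)C([O-])=C | intermediate
10 | ethyl (2R)-2-geranyl-2-methyl-3,5,7-trioxooctanoate | CCOC(=O)[C@](C)(C/C=C(\C)CCC=C(C)C)C(=O)CC(=O)CC(C)=O | intermediate
11 | (4R)-2-acetyl-4-geranyl-3,5-dihydroxy-4-methylcyclohexa-2,5-dien-1-one | CC(=O)C1=C(O)[C@](C)(C/C=C(\C)CCC=C(C)C)C(O)=CC1=O | intermediate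
12 | 1-(2,4,6-trihydroxyphenyl)butan-1-one | CCCC(=O)c1c(O)cc(O)cc1O | starting material
13 | 1-(3-geranyl-2,4,6-trihydroxyphenyl)butan-1-one | CCCC(=O)c1c(O)cc(O)c(C/C=C(\C)CCC=C(C)C)c1O | intermediate
14 | 1-[3-(dimethylaminomethyl)-5-geranyl-2,4,6-trihydroxyphenyl]butan-1-one | CCCC(=O)c1c(O)c(CN(C)C)c(O)c(C/C=C(\C)CCC=C(C)C)c1O | intermediate
15 | 4-butanoyl-2-geranyl-3,5-dihydroxy-6-methylidenecyclohexa-2,4-dien-1-one (o-quinone methide) | CCCC(=O)C1=C(O)C(=C)C(=O)C(C/C=C(\C)CCC=C(C)C)=C1O | intermediate
16 | (4R)-2-acetyl-6-[(3-butanoyl-5-geranyl-2,4,6-trihydroxyphenyl)methyl]-4-geranyl-3,5-dihydroxy-4-methylcyclohexa-2,5-dien-1-one | CCCC(=O)c1c(O)c(C/C=C(\C)CCC=C(C)C)c(O)c(CC2=C(O)[C@@](C)(C/C=C(\C)CCC=C(C)C)C(O)=C(C(C)=O)C2=O)c1O | target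

**Step count and risks**
Total steps: 7. Longest linear sequence: 5 (steps 1, 2, 3, 4, 7); steps 5 and 6 form the second branch.

Three steps most likely to fail:

Step 7 (the proposed new step). The o-hydroxyaryl ketone chromophore may relax by proton transfer to its own carbonyl faster than it expels the amine, and the products absorb at 365 nm, so conversion may stall or the geranyl alkenes may isomerise. The fallback uses known thermal chemistry and sets out from 14. N-Methylation with MeI in Et2O (no base) gives 1-[3-geranyl-2,4,6-trihydroxy-5-(trimethylammoniomethyl)phenyl]butan-1-one iodide F1. With 11 and NaHCO3 in MeOH at rt to 40 °C, F1 loses trimethylamine thermally to the same o-quinone methide 15, which 11 captures. This is the established Mannich-salt route to methylene-bridged acylphloroglucinols, and it comes back to the route at 16.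

Step 4. Enolate 9 may be quenched by proton transfer from the newly formed triketone, or diketene may O-acylate, so that 10 forms in low yield. The fallback sets out from 7. A crossed Claisen condensation of the lithium enolate of 7 (LiHMDS, THF, −78 → 0 °C) with commercial ethyl 2-(2-methyl-1,3-dioxolan-2-yl)acetate gives ethyl (2R)-2-geranyl-2-methyl-6-(2-methyl-1,3-dioxolan-2-yl)-3,5-dioxohexanoate F2. Its masked acetyl cannot be lost, so no symmetrical (achiral) trione can form. Mild ketal hydrolysis (PPTS, wet acetone) then gives isolated 10, where the fallback comes back to the route; 10 is cyclised with LiHMDS as in the second half of step 4.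

Step 5. Direct C-geranylation of 12 competes with O-alkylation, double alkylation and chroman formation, so yields are often 30–45%. The fallback sets out from 12 and changes the electrophile and mechanism. Geraniol and methyl chloroformate (pyridine, CH2Cl2) give geranyl methyl carbonate F3. A Tsuji–Trost C-allylation of 12 with F3 (Pd(PPh3)4 cat., THF, rt) proceeds through the π-geranyl complex and attack at the unhindered terminus, with the E/Z ratio checked by NMR. It comes back to the route at 13.

**Further compounds**
F1 | step 7 | 1-[3-geranyl-2,4,6-trihydroxy-5-(trimethylammoniomethyl)phenyl]butan-1-one iodide | CCCC(=O)c1c(O)c(C[N+](C)(C)C)c(O)c(C/C=C(\C)CCC=C(C)C)c1O.[I-]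
F2 | step 4 | ethyl (2R)-2-geranyl-2-methyl-6-(2-methyl-1,3-dioxolan-2-yl)-3,5-dioxohexanoate | CCOC(=O)[C@](C)(C/C=C(\C)CCC=C(C)C)C(=O)CC(=O)CC1(C)OCCO1
F3 | step 5 | geranyl methyl carbonate | COC(=O)OC/C=C(\C)CCC=C(C)C
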